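**Strategy.** Numbering: five-ring C1(CH3)–C2(OAc)–C3–C4(OH)(iPr)–C5; seven-ring C5–C6(O-aroyl)–C7=C8(CH3)–C9(=O)–C10–C1. The α-methyl enone C7=C8(CH3)–C9=O of the seven-ring is exploited: C8 is disconnected as one carbon inserted between C7 and C9. Dibromocarbene adds to the C7=C9 triethylsilyl enol ether of a trans-hydrindane; opening of the siloxy dibromocyclopropane forms C7–C8 and C8–C9, enlarges the six-ring to the seven-ring and leaves bromine on C8 for methylation. The precursor already holds the trans C1/C5 fusion, a C2 dioxolane and the silylated C4 isopropyl carbinol.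

Key step: step 13

Remark: target numbering is kept for all intermediates; β is the face of the C1 methyl group and α the opposite face; the target is C1 S, C2 S, C4 S, C5 R, C6 R in this numbering; the S enantiomer of 4-(tert-butyldimethylsilyloxy)cyclopent-2-en-1-one is assumed to be purchasable.

Step 1
Reactants: 1 (S)-4-(tert-butyldimethylsilyloxy)cyclopent-2-en-1-one
Product: 2 (S)-4-(tert-butyldimethylsilyloxy)-2-iodocyclopent-2-en-1-one
Conditions: I2, pyridine/CH2Cl2, 0 °C to rt
Reagents that add atoms: iodine (II)
Why: Pyridine-mediated α-iodination of an enone (conjugate addition of pyridine, iodination of the enolate, E1cB loss of pyridine) should place iodine on the α-carbon without touching the C4 stereocentre.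

Step 2
Reactants: 2 (S)-4-(tert-butyldimethylsilyloxy)-2-iodocyclopent-2-en-1-one; 3 methylzinc chloride
Product: 4 (S)-4-(tert-butyldimethylsilyloxy)-2-methylcyclopent-2-en-1-one
Conditions: MeZnCl, Pd(PPh3)4 (5 mol %), THF, 0 °C to rt
Reagents that add atoms: methylzinc chloride (C[Zn]Cl)
Why: Negishi coupling of the α-iodo enone (oxidative addition to zerovalent palladium, transmetalation, reductive elimination) uses a non-basic organozinc, so the base-sensitive 4-silyloxy enone should survive.

Step 3
Reactants: 4 (S)-4-(tert-butyldimethylsilyloxy)-2-methylcyclopent-2-en-1-one; 5 vinylmagnesium bromide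
Product: 6 C2 trimethylsilyl enol ether (C1=C2) carrying the C5 vinyl group trans to the C4 silyloxy group
Conditions: vinylMgBr, CuBr·SMe2 (10 mol %), TMSCl, DMPU, THF, −78 °C; Et3N, pentane work-up
Reagents that add atoms: vinylmagnesium bromide (C=C[Mg]Br); chlorotrimethylsilane (C[Si](C)(C)Cl)
Why: Copper-catalysed conjugate addition with in situ silyl trapping should deliver the vinyl group to C5 anti to the C4 silyloxy group, which sets C5, and fix the enolate regiochemistry as the isolable silyl enol ether.

Step 4
Reactants: 6 C2 trimethylsilyl enol ether; 7 3-bromo-2-methylprop-1-ene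
Product: 9 cyclopentanone with C2 ketone / C1 β-methyl and α-(2-methylallyl) / C5 β-vinyl / C4 α-OTBS, via lithium enolate 8 (not isolated)
Conditions: MeLi, THF, 0 °C; then methallyl bromide, HMPA, −78 to −30 °C
Reagents that add atoms: 3-bromo-2-methylprop-1-ene (CC(=C)CBr)
Why: Regiospecific enolate generation from the silyl enol ether followed by SN2 C-alkylation with the allylic bromide should occur anti to the adjacent C5 vinyl group, setting quaternary C1 with its methyl cis to vinyl (the later trans ring fusion).

Step 5
Reactants: 9 cyclopentanone from step 4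
Product: 10 C2 ethylene ketal (dioxolane) of 9
Conditions: (TMSOCH2)2, TMSOTf (cat.), CH2Cl2, −78 to −20 °C; pyridine quench
Reagents that add atoms: 1,2-bis(trimethylsilyloxy)ethane (C[Si](C)(C)OCCO[Si](C)(C)C)
Why: Silyl triflate-catalysed ketalisation with the bis-silyl glycol (Noyori conditions) should convert the hindered ketone at low temperature without eliminating the β-silyloxy group, and masks C2 before C4 becomes a carbonyl.

Step 6
Reactants: 10 C2 dioxolane
Product: 11 C4 α-alcohol
Conditions: TBAF, THF, 0 °C to rt
Reagents that add atoms: none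
Why: Fluoride desilylation of the secondary silyl ether is safe now that no ketone is β to C4.

Step 7
Reactants: 11 C4 α-alcohol
Product: 12 C4 ketone
Conditions: Dess–Martin periodinane, NaHCO3, CH2Cl2, 0 °C to rt
Reagents that add atoms: none
Why: Buffered Dess–Martin oxidation is neutral enough that the β,γ-unsaturated ketone should not epimerise at C5 or move its vinyl group into conjugation; the ketone is used at once.

Step 8
Reactants: 12 C4 ketone; 13 isopropylmagnesium chloride
Product: 14 C4 tertiary carbinol (4β-OH, 4α-isopropyl)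
Conditions: CeCl3 (anhydrous), iPrMgCl, THF, −78 °C, then 12, −78 to −40 °C
Reagents that add atoms: isopropylmagnesium chloride (CC(C)[Mg]Cl)
Why: Organocerium 1,2-addition suppresses enolisation and β-hydride reduction, and the isopropyl group should attack the α face, anti to the adjacent C5 vinyl group, so the new C4 hydroxyl is β.

Step 9
Reactants: 14 C4 tertiary carbinol
Product: 15 C4 triethylsilyl ether
Conditions: TESOTf, 2,6-lutidine, CH2Cl2, 0 °C to rt
Reagents that add atoms: triethylsilyl trifluoromethanesulfonate (CC[Si](CC)(CC)OS(=O)(=O)C(F)(F)F)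
Why: Silyl triflate silylation is the standard way to cap a hindered tertiary alcohol, which blocks retro-aldol cleavage of C4–C5 in the carbonyl chemistry that follows.

Step 10
Reactants: 15 C4 triethylsilyl ether
Product: 17 keto aldehyde (C6 aldehyde on C5 / C9 methyl ketone on the C10 arm), via bis-ozonide 16 (not isolated)
Conditions: O3, CH2Cl2, −78 °C; PPh3, −78 °C to rt
Reagents that add atoms: ozone ([O-][O+]=O)
Why: Ozonolysis with reductive work-up cleaves both terminal alkenes to the aldehyde and the methyl ketone, while the ketal (no acetal C–H) and the silyl ether are inert.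

Step 11
Reactants: 17 keto aldehyde
Product: 19 trans-hydrindenone (C6=C7–C9=O) with C2 dioxolane and C4 OTES, via aldol adduct 18 (not isolated)
Conditions: KOH, MeOH, 0 °C to rt
Reagents that add atoms: none
Why: In this intramolecular aldol condensation the methyl ketone enolate (C7) closes the six-ring onto the C6 aldehyde and E1cB dehydration gives the enone; the C5 hydrogen lies between two quaternary carbons and should not enolise under these mild conditions, so the trans fusion is kept.

Step 12
Reactants: 19 trans-hydrindenone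
Product: 20 trans-hydrindane C9 triethylsilyl enol ether (C7=C9) with C2 dioxolane and C4 OTES
Conditions: Et3SiH, RhCl(PPh3)3 (2 mol %), toluene, 55 °C
Reagents that add atoms: triethylsilane (CC[SiH](CC)CC)
Why: Rhodium-catalysed 1,4-hydrosilylation of an enone with a monohydrosilane gives the silyl enol ether regiospecifically at C7=C9 and creates no stereocentre.

Step 13
Reactants: 20 C9 triethylsilyl enol ether; 21 bromoform
Product: 23 8-bromo hydroazulen-7-en-9-one with C2 dioxolane and C4 OTES, via siloxy dibromocyclopropane 22 (not isolated)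
Conditions: CHBr3, KOtBu, pentane, −20 °C to rt; then Et3N, MeOH, 50 °C
Reagents that add atoms: bromoform (BrC(Br)Br)
Why: tert-Butoxide deprotonates bromoform and α-elimination of bromide gives dibromocarbene, which adds as an electrophile to the C7=C9 enol ether to give the siloxy dibromocyclopropane 22; on warming in methanol/triethylamine the endo bromide ionises while the shared C7–C9 bond opens in a disrotatory cyclopropyl-to-allyl process pushed by the siloxy oxygen, and methanol removes the silyl group from the resulting oxocarbenium ion to leave the C7=C8(Br)–C9=O bromo enone. The closest known reaction type is the dihalocarbene ring expansion of cyclic silyl enol ethers to 2-halocycloalk-2-enones. The seven-membered ring arises by insertion of C8 into the six-membered ring (cleavage of the zero-atom bridge of the bicyclo[4.1.0] adduct), not by an end-to-end cyclisation, so no ring-closure mode of a direct seven-ring closure applies. No stereocentre is created: the two cyclopropane centres of 22 are erased on opening, adducts from either face converge on 23, and C1, C4 and C5 are remote and untouched. The only selectivity required is site selectivity, secured because the enol ether is the sole electron-rich alkene and its position was fixed by the 1,4-hydrosilylation, so C8 can enter only between C7 and C9. Methanol and triethylamine take up the silyl group and the hydrogen bromide, so no bromosilane or acid reaches the dioxolane or the tertiary silyl ether.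

Step 14
Reactants: 23 8-bromo enone; 3 methylzinc chloride
Product: 24 8-methyl hydroazulen-7-en-9-one with C2 dioxolane and C4 OTES
Conditions: MeZnCl, Pd(PPh3)4 (5 mol %), THF, 50 °C
Reagents that add atoms: methylzinc chloride (C[Zn]Cl)
Why: Negishi coupling of the α-bromo enone installs the C8 methyl under neutral conditions that ketal, silyl ether and enone tolerate.

Step 15
Reactants: 24 8-methyl enone
Product: 25 C2 ketone (C4 OTES, C9 enone)
Conditions: PPTS, acetone/H2O (10:1), 55 °C
Reagents that add atoms: water (O)
Why: Mild acid-catalysed ketal hydrolysis should free the C2 ketone while the very hindered tertiary triethylsilyl ether stays on and the β-silyloxy ketone does not eliminate.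

Step 16
Reactants: 25 C2 ketone
Product: 26 C2 β-alcohol
Conditions: NaBH4, MeOH/CH2Cl2 (1:1), −78 °C
Reagents that add atoms: none
Why: In this chemoselective borohydride reduction the saturated cyclopentanone should react faster than the conjugated α-methyl cycloheptenone at low temperature, and hydride should approach from the α face, away from the angular C1 methyl and the C4 silyloxy group (the 17-keto steroid pattern), giving the 2β-alcohol.

Step 17
Reactants: 26 C2 β-alcohol
Product: 27 C2 β-acetate
Conditions: Ac2O, pyridine, DMAP (cat.), CH2Cl2, rt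
Reagents that add atoms: acetic anhydride (CC(=O)OC(C)=O)
Why: DMAP-catalysed acetylation of the only free hydroxyl installs the target acetate before C6 is oxidised.

Step 18
Reactants: 27 C2 β-acetate
Product: 29 C6,C9 ene-dione (C2 OAc, C4 OTES), via C6 tert-butyl peroxide 28 (not isolated)
Conditions: Pd(OH)2/C (5 mol %), tBuOOH, K2CO3, CH2Cl2, 4 °C
Reagents that add atoms: tert-butyl hydroperoxide (CC(C)(C)OO)
Why: In the palladium hydroxide/tert-butyl hydroperoxide γ-oxidation of enones to 1,4-enediones, a tert-butylperoxyl radical abstracts the γ hydrogen at C6 (allylic and vinylogously α to the ketone), the radical is trapped as the peroxide and Kornblum–DeLaMare loss of tert-butanol gives the C6 ketone.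

Step 19
Reactants: 29 ene-dione
Product: 30 C4 β-hydroxy ene-dione
Conditions: HF·pyridine, pyridine, THF, 0 °C to rt
Reagents that add atoms: none
Why: Buffered fluoride cleavage of the tertiary silyl ether is weakly acidic, which should avoid retro-aldol opening of the new β-hydroxy ketone and enolisation at C5.

Step 20
Reactants: 30 C4 β-hydroxy ene-dione
Product: 31 C4 β / C6 α diol (C9 enone intact)
Conditions: Me4NBH(OAc)3, MeCN/AcOH (1:1), −20 °C
Reagents that add atoms: none
Why: In this Evans–Saksena hydroxyl-directed reduction the C4 hydroxyl exchanges onto boron and delivers hydride intramolecularly to the β face of the neighbouring C6 carbonyl only, which should give the 6α-alcohol (1,3-anti to the C4 hydroxyl) and leave the undirected C9 ketone.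

Step 21
Reactants: 31 diol; 32 4-acetoxybenzoyl chloride
Product: 33 C6 α 4-acetoxybenzoate
Conditions: pyridine, DMAP (cat.), CH2Cl2, 0 °C to rt
Reagents that add atoms: 4-acetoxybenzoyl chloride (CC(=O)Oc1ccc(cc1)C(Cl)=O)
Why: Base-mediated acylation by the acid chloride should select the secondary allylic C6 hydroxyl over the tertiary C4 hydroxyl, and the acid chloride is far more reactive than the aryl acetate it carries.

Step 22
Reactants: 33 C6 α 4-acetoxybenzoate
Product: 34 target, 2β-acetoxy-4β-hydroxy-4α-isopropyl-1β,8-dimethyl-9-oxo-trans-hydroazulen-7-en-6α-yl 4-hydroxybenzoate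
Conditions: NH4OAc, MeOH/H2O (4:1), rt
Reagents that add atoms: none
Why: Chemoselective solvolysis of the phenolic acetate (aryloxide is the best leaving group) should leave the hindered alkyl acetate at C2 and the aryl carboxylate at C6 untouched.

**Compound list**

1 | (S)-4-(tert-butyldimethylsilyloxy)cyclopent-2-en-1-one | O=C1C=C[C@@H](O[Si](C)(C)C(C)(C)C)C1 | starting material
2 | (S)-4-(tert-butyldimethylsilyloxy)-2-iodocyclopent-2-en-1-one | O=C1C(I)=C[C@@H](O[Si](C)(C)C(C)(C)C)C1 | intermediate
3 | methylzinc chloride | C[Zn]Cl | starting material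
4 | (S)-4-(tert-butyldimethylsilyloxy)-2-methylcyclopent-2-en-1-one | O=C1C(C)=C[C@@H](O[Si](C)(C)C(C)(C)C)C1 | intermediate
5 | vinylmagnesium bromide | C=C[Mg]Br | starting material
6 | C2 trimethylsilyl enol ether, C5 vinyl trans to C4 OTBS | C[Si](C)(C)OC1=C(C)[C@H](C=C)[C@@H](O[Si](C)(C)C(C)(C)C)C1 | intermediate
7 | 3-bromo-2-methylprop-1-ene | CC(=C)CBr | starting material
8 | lithium enolate corresponding to 6 | [Li]OC1=C(C)[C@H](C=C)[C@@H](O[Si](C)(C)C(C)(C)C)C1 | intermediate
9 | cyclopentanone: C2 ketone, C1 β-methyl and α-(2-methylallyl), C5 β-vinyl, C4 α-OTBS | O=C1C[C@H](O[Si](C)(C)C(C)(C)C)[C@@H](C=C)[C@]1(C)CC(C)=C | intermediate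
10 | C2 dioxolane of 9 | C1COC2(O1)C[C@H](O[Si](C)(C)C(C)(C)C)[C@@H](C=C)[C@]2(C)CC(C)=C | intermediate
11 | C4 α-alcohol | C1COC2(O1)C[C@H](O)[C@@H](C=C)[C@]2(C)CC(C)=C | intermediate
12 | C4 ketone | C1COC2(O1)CC(=O)[C@@H](C=C)[C@]2(C)CC(C)=C | intermediate
13 | isopropylmagnesium chloride | CC(C)[Mg]Cl | starting material
14 | C4 carbinol, 4β-OH, 4α-isopropyl | C1COC2(O1)C[C@](O)(C(C)C)[C@@H](C=C)[C@]2(C)CC(C)=C | intermediate
15 | C4 triethylsilyl ether of 14 | C1COC2(O1)C[C@](O[Si](CC)(CC)CC)(C(C)C)[C@@H](C=C)[C@]2(C)CC(C)=C | intermediate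
16 | bis-ozonide (both 1,2,4-trioxolanes, mixed configuration at the new ring carbons) | C1COC2(O1)C[C@](O[Si](CC)(CC)CC)(C(C)C)[C@@H](C3OCOO3)[C@]2(C)CC4(C)OCOO4 | intermediate
17 | keto aldehyde: C6 aldehyde on C5, C9 methyl ketone on the C10 arm | C1COC2(O1)C[C@](O[Si](CC)(CC)CC)(C(C)C)[C@@H](C=O)[C@]2(C)CC(C)=O | intermediate
18 | aldol adduct: C6 hydroxy C9 ketone, trans-hydrindane | C1COC2(O1)C[C@](O[Si](CC)(CC)CC)(C(C)C)[C@H]3C(O)CC(=O)C[C@]23C | intermediate
19 | trans-hydrindenone (C6=C7–C9=O), C2 dioxolane, C4 OTES | C1COC2(O1)C[C@](O[Si](CC)(CC)CC)(C(C)C)[C@H]3C=CC(=O)C[C@]23C | intermediate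
20 | trans-hydrindane C9 triethylsilyl enol ether (C7=C9), C2 dioxolane, C4 OTES | C1COC2(O1)C[C@](O[Si](CC)(CC)CC)(C(C)C)[C@H]3CC=C(O[Si](CC)(CC)CC)C[C@]23C | intermediate
21 | bromoform | BrC(Br)Br | starting material
22 | C9-siloxy C8-dibromocyclopropane (C7–C8–C9), either face | C1COC2(O1)C[C@](O[Si](CC)(CC)CC)(C(C)C)[C@H]3CC4C(Br)(Br)C4(O[Si](CC)(CC)CC)C[C@]23C | intermediate
23 | 8-bromo hydroazulen-7-en-9-one, C2 dioxolane, C4 OTES | C1COC2(O1)C[C@](O[Si](CC)(CC)CC)(C(C)C)[C@H]3CC=C(Br)C(=O)C[C@]23C | intermediate
24 | 8-methyl hydroazulen-7-en-9-one, C2 dioxolane, C4 OTES | C1COC2(O1)C[C@](O[Si](CC)(CC)CC)(C(C)C)[C@H]3CC=C(C)C(=O)C[C@]23C | intermediate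
25 | C2 ketone, C4 OTES, C9 enone | O=C1C[C@](O[Si](CC)(CC)CC)(C(C)C)[C@H]2CC=C(C)C(=O)C[C@]12C | intermediate
26 | C2 β-alcohol | O[C@H]1C[C@](O[Si](CC)(CC)CC)(C(C)C)[C@H]2CC=C(C)C(=O)C[C@]12C | intermediate
27 | C2 β-acetate | CC(=O)O[C@H]1C[C@](O[Si](CC)(CC)CC)(C(C)C)[C@H]2CC=C(C)C(=O)C[C@]12C | intermediate
28 | C6 tert-butylperoxy enone (either C6 epimer) | CC(=O)O[C@H]1C[C@](O[Si](CC)(CC)CC)(C(C)C)[C@H]2C(OOC(C)(C)C)C=C(C)C(=O)C[C@]12C | intermediate
29 | C6,C9 ene-dione, C2 OAc, C4 OTES | CC(=O)O[C@H]1C[C@](O[Si](CC)(CC)CC)(C(C)C)[C@H]2C(=O)C=C(C)C(=O)C[C@]12C | intermediate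
30 | C4 β-hydroxy ene-dione | CC(=O)O[C@H]1C[C@](O)(C(C)C)[C@H]2C(=O)C=C(C)C(=O)C[C@]12C | intermediate
31 | C4 β, C6 α diol, C9 enone | CC(=O)O[C@H]1C[C@](O)(C(C)C)[C@H]2[C@H](O)C=C(C)C(=O)C[C@]12C | intermediate
32 | 4-acetoxybenzoyl chloride | CC(=O)Oc1ccc(cc1)C(Cl)=O | starting material
33 | C6 α 4-acetoxybenzoate | CC(=O)O[C@H]1C[C@](O)(C(C)C)[C@H]2[C@H](OC(=O)c3ccc(OC(C)=O)cc3)C=C(C)C(=O)C[C@]12C | intermediate
34 | target (C1 S, C2 S, C4 S, C5 R, C6 R) | CC(=O)O[C@H]1C[C@](O)(C(C)C)[C@H]2[C@H](OC(=O)c3ccc(O)cc3)C=C(C)C(=O)C[C@]12C | target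

**Totals.** Total step count: 22. Longest linear sequence: 22 steps (fully linear from 1).

**Steps most likely to fail**

Step 18. Hydrogen abstraction at the crowded C6 methylene may be slow or unselective (competing attack at the C8 methyl, or stalling at the peroxide). The fallback sets out from 27: soft enolisation (TBSOTf, Et3N, CH2Cl2) should give the C6=C7/C8=C9 tert-butyldimethylsilyl dienol ether F1. Peracid oxidation at the terminal C6=C7 bond (mCPBA, NaHCO3, vinylogous Rubottom oxidation, as used for 6-hydroxylation of steroidal dienol ethers) should then give the C6-hydroxy enone F2 as either epimer. Dess–Martin oxidation of F2 returns to the route at 29.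

Step 13. The enol ether may be cleaved by tert-butoxide or by adventitious water before the carbene adds, or the dibromocyclopropane may open incompletely. The fallback sets out from 20: Simmons–Smith cyclopropanation (Et2Zn, CH2I2) should give the C9-siloxy cyclopropane F3. Oxidative opening of the shared C7–C9 bond with FeCl3 in DMF/pyridine (Ito–Saegusa ring expansion) should give the C7-chloro cycloheptanone F4. NaOAc in methanol should eliminate hydrogen chloride to the cyclohept-7-en-9-one F5. Pyridine-mediated α-iodination (I2, pyridine) should give the 8-iodo enone F6, and Negishi methylation (MeZnCl, Pd(PPh3)4) returns to the route at 24.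

Step 4. During the slow quaternising alkylation, proton transfer between product and enolate may move the enolate to C3 and expel the C4 silyloxy group (β-elimination), or alkylation may occur on oxygen. The fallback sets out from 6: the lithium enolate 8 (MeLi) is O-acylated at −78 °C with 2-methylallyl chloroformate to the 2-methylallyl enol carbonate F7. Decarboxylative Tsuji allylation (Pd(PPh3)4 cat., THF, rt) should then form the C1–C10 bond under neutral conditions, anti to the C5 vinyl group, returning to the route at 9.

**Further compounds**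

F1 | step 18 | C6=C7/C8=C9 tert-butyldimethylsilyl dienol ether of 27 | CC(=O)O[C@H]1C[C@](O[Si](CC)(CC)CC)(C(C)C)[C@H]2C=CC(C)=C(O[Si](C)(C)C(C)(C)C)C[C@]12C
F2 | step 18 | C6-hydroxy enone (either C6 epimer) | CC(=O)O[C@H]1C[C@](O[Si](CC)(CC)CC)(C(C)C)[C@H]2C(O)C=C(C)C(=O)C[C@]12C
F3 | step 13 | C9-siloxy cyclopropane (C7–C8–C9) | C1COC2(O1)C[C@](O[Si](CC)(CC)CC)(C(C)C)[C@H]3CC4CC4(O[Si](CC)(CC)CC)C[C@]23C
F4 | step 13 | C7-chloro cycloheptan-9-one | C1COC2(O1)C[C@](O[Si](CC)(CC)CC)(C(C)C)[C@H]3CC(Cl)CC(=O)C[C@]23C
F5 | step 13 | hydroazulen-7-en-9-one without C8 substituent | C1COC2(O1)C[C@](O[Si](CC)(CC)CC)(C(C)C)[C@H]3CC=CC(=O)C[C@]23C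
F6 | step 13 | 8-iodo hydroazulen-7-en-9-one | C1COC2(O1)C[C@](O[Si](CC)(CC)CC)(C(C)C)[C@H]3CC=C(I)C(=O)C[C@]23C
F7 | step 4 | 2-methylallyl enol carbonate of the C1=C2 enolate | CC(=C)COC(=O)OC1=C(C)[C@H](C=C)[C@@H](O[Si](C)(C)C(C)(C)C)C1
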